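The vessel is closed, stirred and isothermal, X is charged once, and the readings showed QE, so I reckoned each flask's yield from how the earlier curves level off.

| flask | Z | X | remark | time |
|---|---|---|---|---|
| noon | 18 mM | 36 mM | run made earlier |  |
| autumn | 55 mM | 36 mM | run made earlier |  |
| spring | 30 mM | 16 mM | run made earlier |  |
| ash | 50 mM | 25.0 mM |  | 15 h |
| elm | 30 mM | 36.0 mM |  | 15 h |
| larch | 15 mM | 12.0 mM |  | 15 h |
| birch | 20 mM | 36.0 mM |  | 15 h |

- noon (time / h: QE / %): 0.833: 7.2; 1.50: 13.0; 3.00: 19.1; 6.00: 33.2; 10.0: 41.1
- autumn (time / h: QE / %): 1.00: 7.8; 2.50: 16.8; 5.00: 26.9; 8.00: 33.0; 10.0: 32.1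
- spring (time / h: QE / %): 2.00: 5.5; 4.00: 12.1; 6.00: 16.3; 8.00: 17.2; 10.0: 19.9

(readings scatter by 1 percentage point)

- the numbers in the tables scatter by 1 percentage point (one standard deviation)

* the flasks by amount of QE, in percent of the Z charged, highest first, at 15 h (ash / elm / larch / birch)
* the amount of QE, in percent of the Z charged of the flask you put first, at 15 h
* the amount of QE, in percent of the Z charged of the flask you put last, at 15 h

1. Autumn levelled near 33.0%, which is 18.1 mM of QE from 36 mM of X. Spring reached 19.9%, or 5.97 mM from 16 mM. Had every X become QE, autumn would have reached 65.5%. So I supposed that X is shared between a route to QE whose rate grows with Z and a loss whose rate does not.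

2. Treating both runs as finished and taking Z midway through each, I got 45.2 mM from autumn and 45.4 mM from spring. Their mean, 45.3 mM, is a reading that I called H, the crossover level: the Z at which the two routes run equally fast. The share of X reaching QE is then Z/(Z+H), and Z/H is a selectivity factor.

3. Two extremes can be solved in the head. Holding Z at its charge through the run put larch at 19.9%. Holding Z at its final level, charge minus QE, gave 17.2%. Z falls as QE forms, so the share drifts from the first toward the second, and I expected larch between them.

4. For birch the extremes were 55.2% and 38.5%. My midpoints were birch 46.9%, elm 41.8%, ash 24.6% and larch 18.6%.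

The forecast gave the same order, birch > elm > ash > larch, but its numbers differ from my midpoints: top 44% (40% to 49%) and low 17.5% (15% to 21%). Its ground was “The best reading is that X is also lost by its own first-order decay”.

The flasks gave birch > elm > ash > larch, with top 45.7% and low 19.7%.

    Z ⇌ Q (K = 0.670, k = 4.90 × 10⁻⁴ /s)
    X → E (k = 0.00440 /s)
    Q + E → QE (k = 0.00260 /M/s)
    QE ⇌ D (K = 0.160, k = 1.40 × 10⁻⁴ /s)
    E → G (k = 2.80 × 10⁻⁵ /s)

Larch held 19.7% at 15 h, inside its bracket. The flask holds what H does not show: at 15.0 h the Z charged to larch stood partly as 46.2% Z and 30.9% Q, a pair whose step, taken by itself, relaxes with a half-life of 0.158 h, shorter than the run. The neighbouring flask is larch with Z raised to 38 mM. The same H gave extremes of 14.4% and 13.3%, a narrower bracket than for larch, and that flask, just above the upper extreme, held QE at 14.5%.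

The readings are calculated from invented constants; noise was put on by code.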